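The pyranone ring C of the (2S)-flavanone is disconnected at C3–C4 and O1–C8a. Its O1–C2–C3 edge then becomes a terminal oxirane on ring B that already holds the C2 configuration, and the C4–C4a–C8a edge of ring A becomes a 2-(2-fluoroaryl)-1,3-dithiane, with C4 as a masked acyl anion and C8a as an aryl fluoride. In one flask the lithiated dithiane opens the (R)-epoxide at its CH2 terminus and the alkoxide set free at C2 displaces the ortho fluoride, closing ring C while C4 is still a dithioketal, so that no retro-aldol or retro-oxa-Michael pathway can erode C2. Dithioketal hydrolysis and MOM cleavage then give abyssinone-IV.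

Key step: step 7

Remark on the chemistry: flavanone numbering is used throughout (O1, C2, C3, C4, C4a, C8a; ring A is the fused benzo ring, ring B the 2-aryl group, ring C the pyranone). The stereocentre of the target is read as (2S), and compounds 1 and 7 and all named reagents are assumed to be commercial.

Step 1
Reactants: 1 methyl 3,5-dibromo-4-hydroxybenzoate
Product: 2 methyl 3,5-dibromo-4-(methoxymethoxy)benzoate
Conditions: MOMCl, i-Pr2NEt, CH2Cl2, 0 °C → rt
Reagents that add atoms: chloromethyl methyl ether (MOMCl), COCCl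
Why: O-alkylation (MOM protection) of the acidic, doubly ortho-brominated phenol with the reactive α-chloro ether should be clean and gives an ether that later withstands palladium, organolithium and alkoxide chemistry.

Step 2
Reactants: 2 methyl 3,5-dibromo-4-(methoxymethoxy)benzoate
Product: 3 methyl 4-(methoxymethoxy)-3,5-bis(3-methylbut-2-en-1-yl)benzoate
Conditions: Pd(PPh3)4, LiCl, DMF, 100 °C
Reagents that add atoms: tributyl(3-methylbut-2-en-1-yl)stannane, CCCC[Sn](CCCC)(CCCC)CC=C(C)C
Why: Double Stille coupling, in which oxidative addition into each C–Br bond and transfer of the prenyl group from tin through its unsubstituted CH2 terminus should give the linear 3-methylbut-2-enyl arene under neutral conditions that spare the ester and the MOM ether.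

Step 3
Reactants: 3 methyl 4-(methoxymethoxy)-3,5-bis(3-methylbut-2-en-1-yl)benzoate
Product: 4 2-chloro-1-[4-(methoxymethoxy)-3,5-bis(3-methylbut-2-en-1-yl)phenyl]ethan-1-one
Conditions: ICH2Cl, MeLi·LiBr, THF, −78 °C; AcOH, −78 °C
Reagents that add atoms: chloroiodomethane, ClCI
Why: Carbenoid homologation of an ester, in which chloromethyllithium formed in situ by iodine–lithium exchange adds to the ester, the tetrahedral lithium hemiketal persists at −78 °C and only the cold acidic quench releases the chloromethyl ketone, so a second addition is avoided and no electrophilic chlorine source ever meets the prenyl alkenes.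

Step 4
Reactants: 4 2-chloro-1-[4-(methoxymethoxy)-3,5-bis(3-methylbut-2-en-1-yl)phenyl]ethan-1-one
Product: 6 (2R)-2-[4-(methoxymethoxy)-3,5-bis(3-methylbut-2-en-1-yl)phenyl]oxirane, via chlorohydrin 5 (not isolated)
Conditions: RuCl(p-cymene)[(S,S)-TsDPEN] (cat.), HCO2H/Et3N, MeCN, rt; then aq NaOH, THF, 0 °C → rt
Reagents that add atoms: none
Why: Noyori–Ikariya asymmetric transfer hydrogenation of an aryl chloromethyl ketone, in which the (S,S)-catalyst (the one that reduces acetophenone to (S)-1-phenylethanol) should deliver hydride in the same spatial sense to the Si face of 4 and so set the (R)-carbinol centre (CH2Cl outranks aryl), after which hydroxide closes the oxirane by intramolecular Williamson displacement at CH2 (3-exo-tet) without touching that centre.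

Step 5
Reactants: 7 2-fluoro-4-hydroxybenzaldehyde
Product: 8 4-(1,3-dithian-2-yl)-3-fluorophenol
Conditions: HS(CH2)3SH, BF3·OEt2, CH2Cl2, 0 °C → rt
Reagents that add atoms: propane-1,3-dithiol, SCCCS
Why: Lewis acid-catalysed dithioacetalisation of the aldehyde is fast and is run on the free phenol because a MOM ether would not survive BF3·OEt2 in the presence of a thiol.

Step 6
Reactants: 8 4-(1,3-dithian-2-yl)-3-fluorophenol
Product: 9 2-[2-fluoro-4-(methoxymethoxy)phenyl]-1,3-dithiane
Conditions: MOMCl, i-Pr2NEt, CH2Cl2, 0 °C → rt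
Reagents that add atoms: chloromethyl methyl ether (MOMCl), COCCl
Why: MOM protection by O-alkylation of the phenoxide, to which the dithiane is inert, removes the acidic proton that would otherwise quench the carbanion of the next step and deactivate ring A towards substitution.

Step 7
Reactants: 9 2-[2-fluoro-4-(methoxymethoxy)phenyl]-1,3-dithiane; 6 (2R)-2-[4-(methoxymethoxy)-3,5-bis(3-methylbut-2-en-1-yl)phenyl]oxirane
Product: 12 (2S)-7-(methoxymethoxy)-2-[4-(methoxymethoxy)-3,5-bis(3-methylbut-2-en-1-yl)phenyl]spiro[chromane-4,2'-[1,3]dithiane], via lithiodithiane 10 (not isolated), via alkoxide 11 (not isolated)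
Conditions: n-BuLi, THF, −78 °C; 6, DMPU, −78 → 0 °C; then t-BuOK, 65 °C
Reagents that add atoms: none
Why: n-BuLi removes the dithiane C–H of 9 (the most acidic proton, stabilised by two sulfur atoms and the aryl group) to give 10, which opens epoxide 6 by SN2 attack at the unsubstituted CH2 carbon to forge C3–C4 and release the C2 alkoxide 11; after exchange to the potassium alkoxide this oxygen adds to the fluorine-bearing carbon of ring A next to the dithiane and fluoride leaves, forging O1–C8a. The closest known reactions are the opening of aryl oxiranes by 2-aryl-2-lithio-1,3-dithianes and the t-BuOK-mediated cyclisation of 3-(2-fluorophenyl)propan-1-ols to chromans, here run consecutively in one flask. Ring C closes as a six-membered ring by intramolecular nucleophilic aromatic substitution (addition–elimination at C8a, formally 6-exo-trig), helped by the gem-disubstitution at the spiro carbon C4. No stereocentre is created: C2 is never a reacting centre, because the carbanion attacks CH2 and the C2–O bond stays intact, so (R)-6 should give (2S)-12 with full fidelity, the descriptor changing only through the CIP priorities. The step needs terminal regioselectivity in the epoxide opening, secured by the bulk and softness of the tertiary carbanion, by DMPU in place of a Lewis acid and by the two ortho prenyl groups that twist the 4-OMOM donor out of conjugation, and it needs deprotonation at the dithiane and not between F and OMOM, which the far greater acidity of the dithiane C–H secures at −78 °C. Keeping C4 as a dithioketal removes every carbonyl-based escape (retro-aldol, dehydration to a chalcone, retro-oxa-Michael racemisation) from the strongly basic medium.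

Step 8
Reactants: 12 (2S)-7-(methoxymethoxy)-2-[4-(methoxymethoxy)-3,5-bis(3-methylbut-2-en-1-yl)phenyl]spiro[chromane-4,2'-[1,3]dithiane]
Product: 13 (2S)-7-(methoxymethoxy)-2-[4-(methoxymethoxy)-3,5-bis(3-methylbut-2-en-1-yl)phenyl]-2,3-dihydro-4H-chromen-4-one
Conditions: MeI, CaCO3, MeCN/H2O, 45 °C
Reagents that add atoms: water, O
Why: Alkylative dithioketal hydrolysis, in which S-methylation makes sulfur a leaving group and the benzylic thionium ion (stabilised by O1 and the 7-alkoxy group) is captured by water, while the neutral CaCO3-buffered medium should leave the prenyl alkenes, the MOM ethers and the base-labile C2 centre untouched.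

Step 9
Reactants: 13 (2S)-7-(methoxymethoxy)-2-[4-(methoxymethoxy)-3,5-bis(3-methylbut-2-en-1-yl)phenyl]-2,3-dihydro-4H-chromen-4-one
Product: 14 abyssinone-IV, (2S)-7-hydroxy-2-[4-hydroxy-3,5-bis(3-methylbut-2-en-1-yl)phenyl]-2,3-dihydro-4H-chromen-4-one
Conditions: aq HCl, MeOH, 40 °C
Reagents that add atoms: none
Why: Acid-catalysed acetal exchange with methanol removes both MOM groups, C2 should stay configurationally stable because no enolate (the entry to retro-oxa-Michael ring opening) forms in acid, and a short reaction time should limit acid-promoted cyclisation of the phenol onto the prenyl groups.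

Compound list
1 | methyl 3,5-dibromo-4-hydroxybenzoate | COC(=O)c1cc(Br)c(O)c(Br)c1 | starting material
2 | methyl 3,5-dibromo-4-(methoxymethoxy)benzoate | COCOc1c(Br)cc(cc1Br)C(=O)OC | intermediate
3 | methyl 4-(methoxymethoxy)-3,5-bis(3-methylbut-2-en-1-yl)benzoate | COCOc1c(CC=C(C)C)cc(cc1CC=C(C)C)C(=O)OC | intermediate
4 | 2-chloro-1-[4-(methoxymethoxy)-3,5-bis(3-methylbut-2-en-1-yl)phenyl]ethan-1-one | COCOc1c(CC=C(C)C)cc(cc1CC=C(C)C)C(=O)CCl | intermediate
5 | (1R)-2-chloro-1-[4-(methoxymethoxy)-3,5-bis(3-methylbut-2-en-1-yl)phenyl]ethan-1-ol | COCOc1c(CC=C(C)C)cc(cc1CC=C(C)C)[C@@H](O)CCl | intermediate (not isolated)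
6 | (2R)-2-[4-(methoxymethoxy)-3,5-bis(3-methylbut-2-en-1-yl)phenyl]oxirane | COCOc1c(CC=C(C)C)cc(cc1CC=C(C)C)[C@@H]1CO1 | intermediate
7 | 2-fluoro-4-hydroxybenzaldehyde | O=Cc1ccc(O)cc1F | starting material
8 | 4-(1,3-dithian-2-yl)-3-fluorophenol | Oc1ccc(C2SCCCS2)c(F)c1 | intermediate
9 | 2-[2-fluoro-4-(methoxymethoxy)phenyl]-1,3-dithiane | COCOc1ccc(C2SCCCS2)c(F)c1 | intermediate
10 | 2-[2-fluoro-4-(methoxymethoxy)phenyl]-2-lithio-1,3-dithiane | COCOc1ccc(C2([Li])SCCCS2)c(F)c1 | intermediate (not isolated)
11 | lithium (1S)-2-{2-[2-fluoro-4-(methoxymethoxy)phenyl]-1,3-dithian-2-yl}-1-[4-(methoxymethoxy)-3,5-bis(3-methylbut-2-en-1-yl)phenyl]ethan-1-olate | COCOc1c(CC=C(C)C)cc(cc1CC=C(C)C)[C@@H]([O-])CC1(SCCCS1)c1ccc(OCOC)cc1F.[Li+] | intermediate (not isolated)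
12 | (2S)-7-(methoxymethoxy)-2-[4-(methoxymethoxy)-3,5-bis(3-methylbut-2-en-1-yl)phenyl]spiro[chromane-4,2'-[1,3]dithiane] | COCOc1c(CC=C(C)C)cc(cc1CC=C(C)C)[C@@H]1CC2(SCCCS2)c2ccc(OCOC)cc2O1 | intermediate
13 | (2S)-7-(methoxymethoxy)-2-[4-(methoxymethoxy)-3,5-bis(3-methylbut-2-en-1-yl)phenyl]-2,3-dihydro-4H-chromen-4-one | COCOc1c(CC=C(C)C)cc(cc1CC=C(C)C)[C@@H]1CC(=O)c2ccc(OCOC)cc2O1 | intermediate
14 | abyssinone-IV, (2S)-7-hydroxy-2-[4-hydroxy-3,5-bis(3-methylbut-2-en-1-yl)phenyl]-2,3-dihydro-4H-chromen-4-one | CC(C)=CCc1cc([C@@H]2CC(=O)c3ccc(O)cc3O2)cc(CC=C(C)C)c1O | target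

Total step count: 9
Longest linear sequence: 7 steps (steps 1, 2, 3, 4, 7, 8 and 9, from compound 1)

Steps most likely to fail

Step 7. The ring closure may stall because the fluoride sits on a ring that carries no electron-withdrawing group once C4 is masked. The hot alkoxide medium may meanwhile move the prenyl double bonds into conjugation with ring B. The fallback uses known chemistry in two operations instead of one and sets out from 6. Commercial 2-bromo-4-hydroxybenzaldehyde is taken through the operations of steps 5 and 6 to 3-bromo-4-(1,3-dithian-2-yl)phenol F1 and then 2-[2-bromo-4-(methoxymethoxy)phenyl]-1,3-dithiane F2. F2 is deprotonated with lithium diisopropylamide (no bromine–lithium exchange) and opens 6 in THF/DMPU at −78 → 0 °C to give, after aqueous quench, (1S)-2-{2-[2-bromo-4-(methoxymethoxy)phenyl]-1,3-dithian-2-yl}-1-[4-(methoxymethoxy)-3,5-bis(3-methylbut-2-en-1-yl)phenyl]ethan-1-ol F3. A copper-catalysed Ullmann-type etherification (CuI, 3,4,7,8-tetramethyl-1,10-phenanthroline, Cs2CO3, toluene, 110 °C) then closes O1–C8a under weakly basic conditions and returns to the route at 12.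

Step 2. The second coupling next to the OMOM group may be slow, leaving mono-coupled or protodebrominated material. Allyl transposition at palladium may also deliver 1,1-dimethylallyl isomers. The fallback sets out from 2. A double Suzuki–Miyaura coupling with allylboronic acid pinacol ester (Pd(dppf)Cl2, CsF, THF, reflux), for which transposition is immaterial, should give methyl 4-(methoxymethoxy)-3,5-di(prop-2-en-1-yl)benzoate F4. Olefin cross-metathesis with 2-methylbut-2-ene (second-generation Grubbs catalyst, (H2IMes)(PCy3)Cl2Ru=CHPh, CH2Cl2, 40 °C) then converts both allyl groups into prenyl groups and returns to the route at 3.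

Step 3. The carbenoid may decompose before it adds to the electron-rich ester, or the hemiketal may collapse early and take up a second carbenoid. The fallback replaces asymmetric reduction by resolution and sets out from 3. Reduction with i-Bu2AlH (CH2Cl2, −78 °C) should give [4-(methoxymethoxy)-3,5-bis(3-methylbut-2-en-1-yl)phenyl]methanol F5, and MnO2 oxidation gives 4-(methoxymethoxy)-3,5-bis(3-methylbut-2-en-1-yl)benzaldehyde F6. Corey–Chaykovsky methylenation (trimethylsulfonium iodide, NaH, DMSO/THF) gives racemic 2-[4-(methoxymethoxy)-3,5-bis(3-methylbut-2-en-1-yl)phenyl]oxirane F7. Jacobsen hydrolytic kinetic resolution with (salen)Co(OAc), using the catalyst enantiomer that hydrolyses the (S)-epoxide and 0.55 equiv of water, should leave the (R)-epoxide and turn the other half into (1S)-1-[4-(methoxymethoxy)-3,5-bis(3-methylbut-2-en-1-yl)phenyl]ethane-1,2-diol F8. The route is rejoined at 6, with 4 and 5 bypassed.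

Further compounds
F1 | step 7 | 3-bromo-4-(1,3-dithian-2-yl)phenol | Oc1ccc(C2SCCCS2)c(Br)c1
F2 | step 7 | 2-[2-bromo-4-(methoxymethoxy)phenyl]-1,3-dithiane | COCOc1ccc(C2SCCCS2)c(Br)c1
F3 | step 7 | (1S)-2-{2-[2-bromo-4-(methoxymethoxy)phenyl]-1,3-dithian-2-yl}-1-[4-(methoxymethoxy)-3,5-bis(3-methylbut-2-en-1-yl)phenyl]ethan-1-ol | COCOc1c(CC=C(C)C)cc(cc1CC=C(C)C)[C@@H](O)CC1(SCCCS1)c1ccc(OCOC)cc1Br
F4 | step 2 | methyl 4-(methoxymethoxy)-3,5-di(prop-2-en-1-yl)benzoate | COCOc1c(CC=C)cc(cc1CC=C)C(=O)OC
F5 | step 3 | [4-(methoxymethoxy)-3,5-bis(3-methylbut-2-en-1-yl)phenyl]methanol | COCOc1c(CC=C(C)C)cc(CO)cc1CC=C(C)C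
F6 | step 3 | 4-(methoxymethoxy)-3,5-bis(3-methylbut-2-en-1-yl)benzaldehyde | COCOc1c(CC=C(C)C)cc(C=O)cc1CC=C(C)C
F7 | step 3 | racemic 2-[4-(methoxymethoxy)-3,5-bis(3-methylbut-2-en-1-yl)phenyl]oxirane | COCOc1c(CC=C(C)C)cc(C2CO2)cc1CC=C(C)C
F8 | step 3 | (1S)-1-[4-(methoxymethoxy)-3,5-bis(3-methylbut-2-en-1-yl)phenyl]ethane-1,2-diol | COCOc1c(CC=C(C)C)cc(cc1CC=C(C)C)[C@H](O)CO
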